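The free catalyst is single-handed, so in this dynamic kinetic resolution you watch two substrate peaks part while the racemization catalyst pulls them back together.

| flask | left-handed substrate | right-handed substrate | partner | free catalyst | precatalyst | remark | time |
|---|---|---|---|---|---|---|---|
| blue | 20 mM | 20 mM | 2.2 equiv | 2.8 mol% | 8.2 mol% | the very flask that is asked about, followed so far |  |
| violet | 20 mM | 20 mM | 1.5 equiv | 2.8 mol% | 8.2 mol% | run made earlier |  |
| flask | 20 mM | 20 mM | 2.20 equiv | 2.8 mol% | 8.2 mol% |  | 2.5 h |

- free catalyst is single-handed; left-handed substrate and right-handed substrate are mirror images of each other, charged as a racemate, each of them at the stated concentration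
- steps thought possible: partner + free catalyst + left-handed substrate -> free catalyst + left-handed product; partner + free catalyst + right-handed substrate -> free catalyst + right-handed product; left-handed substrate + racemization catalyst <-> right-handed substrate + racemization catalyst; partner + precatalyst -> racemization catalyst + spent reagent; racemization catalyst <-> dormant form
- an excess is the difference of the two amounts in percent of their sum
- an excess is below zero if the other one leads

- part of the left-handed substrate and right-handed substrate charged together that has reacted at 2.5 h
- excess of left-handed product over right-handed product in the product at 2.5 h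
- excess of right-handed substrate over left-handed substrate among what is left of the two at 2.5 h

| run | time / min | left-handed substrate / % | right-handed substrate / % | left-handed product / % |
|---|---|---|---|---|
| blue | 8.00 | 49 | 49 | 2 |
| blue | 20.0 | 45 | 47 | 5 |
| blue | 40.0 | 39 | 43 | 12 |
| blue | 60.0 | 39 | 42 | 18 |
| violet | 8.00 | 47 | 51 | 3 |
| violet | 20.0 | 45 | 49 | 5 |
| violet | 50.0 | 44 | 44 | 8 |
| violet | 120 | 38 | 40 | 21 |

(scatter of a reading: 1.5 percentage points)

Read the blue table row by row. At 8.00 min the two substrates both stand at 49%. At 20.0 min the right-handed substrate leads by 2 percentage points, then by 4 points at 40.0 min and 3 points at 60.0 min, so the lead has stopped widening within the scatter.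

A standing gap means two rates match. Call λ the mean first-order loss of the two substrates together, which opens the gap, and let racemization close it in proportion to its size. Then, for as long as both rates hold still, the excess eS is λ divided by the closing rate, and time drops out of that quotient; λ and the closing rate can each still drift with time.

The last two blue rows give eS = 4.29% as a reading, give or take 1.8 points. The substrates left at 60.0 min give λ = 0.00351 min⁻¹. Their quotient is τ = 12.2 min, the closing time, that is, the excess held per unit of λ.

The flask has blue's recipe, so if λ and the closing rate stay as read, your own reckoning for eS at 2.5 h is near 4.29%; that is an assumption, and the reckoning says nothing about c or eP.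

The forecast gives c = 39%, eP = 90% and eS = 4%, judging “so racemization keeps pace”.

The flask gives c = 35.0%, eP = 84.0% and eS = 4.31%.

    partner + free catalyst + left-handed substrate → free catalyst + left-handed product (k = 4.74 L² mol⁻² s⁻¹)
    partner + free catalyst + right-handed substrate → free catalyst + right-handed product (k = 0.381 L² mol⁻² s⁻¹)
    left-handed substrate + racemization catalyst ⇌ right-handed substrate + racemization catalyst, rate k3*[racemization catalyst]*[left-handed substrate] forward; the back reaction follows from the equilibrium constant (k = 0.446 L mol⁻¹ s⁻¹)
    partner + precatalyst → racemization catalyst + spent reagent (k = 0.0261 L mol⁻¹ s⁻¹)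
    racemization catalyst ⇌ dormant form (K = 0.827, k = 2.05 × 10⁻⁴ s⁻¹)

The flask's own mean loss is λ = 0.00287 min⁻¹, and multiplied by τ it gives eS = 3.50%, which is 0.81 points under the flask's 4.31% and inside the reading's scatter. Now take the neighbour charged with 4.8 mol% of free catalyst, everything else unchanged. It reaches c = 47.7%, so its λ is 0.00432 min⁻¹, and the same τ gives eS = 5.27%. That neighbour stands at eS = 6.16%.

All runs were generated by integration with made-up constants; noise was put on by code.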